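Its constants were chosen freely; the result is computed.

Which flask ends highest in excess of left-handed product over right-handed product? Keep the flasks, steps and conventions in front of you:

| flask | left-handed substrate | partner | right-handed substrate | temperature | time | remark |
|---|---|---|---|---|---|---|
| Friday's | 0.10 M | 0.400 M | 0.10 M | 65 °C | 1.0 min |  |
| Saturday's | 0.10 M | 0.400 M | 0.10 M | 35 °C | 1.0 min |  |
| Wednesday's | 0.10 M | 0.400 M | 0.10 M |  | 1.0 min | at 95 °C until 40 s, from then on at 35 °C |
| Monday's | 0.10 M | 0.400 M | 0.10 M | 95 °C | 1.0 min |  |

    left-handed substrate ⇌ achiral form (K1 = 0.036, k1 = 0.014 s⁻¹, Ea1 = 91.0 kJ mol⁻¹, ΔH1 = −88.0 kJ mol⁻¹)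
    partner + right-handed substrate → right-handed product (k2 = 0.0058 M⁻¹ s⁻¹, Ea2 = 65.0 kJ mol⁻¹)
    partner → decomposition product (k3 = 1.2 × 10⁻⁵ s⁻¹, Ea3 = 94.0 kJ mol⁻¹)
    right-handed substrate ⇌ achiral form (K1 = 0.036, k1 = 0.014 s⁻¹, Ea1 = 91.0 kJ mol⁻¹, ΔH1 = −88.0 kJ mol⁻¹)
    achiral form → side product (k5 = 0.35 s⁻¹, Ea5 = 67.0 kJ mol⁻¹)
    partner + left-handed substrate → left-handed product (k6 = 0.054 M⁻¹ s⁻¹, Ea6 = 62.0 kJ mol⁻¹)
    partner ⇌ dormant form (K7 = 2.0, k7 = 0.023 s⁻¹, Ea7 = 85.0 kJ mol⁻¹, ΔH7 = −4.00 kJ mol⁻¹)
    (constants at 35 °C)

- partner is single-handed; left-handed substrate and right-handed substrate are mirror images of each other, charged as a racemate, each of them at the stated concentration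
- the constants hold at 35 °C; other temperatures follow from the activation energies and enthalpies
- an excess is the difference of the two amounts in percent of their sum
- an excess is below zero if the other one leads
- the handed part of partner does not stay in what it makes, so the products of the two hands are mirror images too

1. the flask that comes out highest in excess of left-handed product over right-handed product, or "all alike" when all lie within 1.5 percentage points (Friday's / Saturday's / Wednesday's / Monday's / all alike)
2. excess of left-handed product over right-handed product at the end, Friday's
3. excess of left-handed product over right-handed product at the end, Saturday's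
4. excess of left-handed product over right-handed product at the end, Wednesday's
5. excess of left-handed product over right-handed product at the end, Monday's

Start from c(partner), the free form. Both capture steps are first order in it, so it cancels from their ratio, the selectivity factor. In Monday's flask at 95 °C that factor is 7.69. With equal substrates the excess is this factor less one over the factor plus one, here 77.0 %. But c(partner) does not cancel against the change of hand.

Now descend the ladder for Monday's flask. Achiral form goes on to side product at 24.8 s⁻¹. It returns to substrate at 34300 s⁻¹, which is faster than that. Partner and dormant form then balance, with 39.2 % of the pair free, relaxing at 8.43 s⁻¹. Next, each substrate enters achiral form at 4.57 s⁻¹. Below that comes capture. Take the halfway point, where partner and dormant form together hold 0.300 M. Left-handed substrate is then captured at 0.328 s⁻¹ and right-handed substrate at 0.0426 s⁻¹. Decomposition comes last, at 0.00474 s⁻¹.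

Define the lag as the difference of the two capture rates over twice the rate of entering achiral form. It is the shortfall of left-handed substrate, as a fraction of both substrates together: 0.0312 on Monday's. Multiply the selectivity factor by one minus the lag, and divide by one plus the lag. Put that into the excess rule, and Monday's gives 75.7 %. Wednesday's stays hot for 40 s, about 10.7 capture half-lives, so reckon it as Monday's: 75.7 %. Friday's, at 65 °C, has factor 8.39 and lag 0.0681, which gives 76.0 %.

Saturday's is where my reckoning stops. Its factor is 9.31 and its halfway lag 0.172, but the time for a substrate to enter achiral form is 71.4 s, longer than the 1.0 min run, so I cannot assume a steady lag. I therefore commit to a rough bracket for Saturday's, taking that lag as a guess and not as a limit: above 73.6 % and below 80.6 %. That bracket spans 7 percentage points against a margin of 1.5 points, so I give no verdict.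

The forecast goes further and says all alike, with 76 % for Friday's, 75.5 % for Saturday's, 75.9 % for Wednesday's and 75.9 % for Monday's. Its ground for the hot flasks is that “substrate racemises through the achiral form much faster than it is captured”. For Saturday's, which it calls the least certain, it takes racemisation as slow and reaches nearly the same value by a coarse hand march.

The flasks give 76.0 % for Friday's, 75.9 % for Saturday's, 75.7 % for Wednesday's and 75.7 % for Monday's, so the outcome is all alike, as forecast. Watch the substrate pair in Wednesday's flask. At 0.667 min left-handed substrate reads 0.215 % and right-handed substrate 0.223 %, a ratio of 0.964. Put the free partner of that reading in place of the halfway figure: the lag becomes 0.0194, which gives a ratio of 0.962.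

Now raise partner in Wednesday's recipe to 1.6 M. The selectivity factor stays 7.69, but the lag grows with the partner pool to 0.156, which gives 69.8 %. That flask computes to 70.7 %; Wednesday's answer has moved 5 points by 1.59 M of partner, and a run there breaks the forecast's verdict.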